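(All runs were generated by integration on assumed constants, noise included.)

Minutes. Left over from the epsilon run: its readings show no number of chains, so the meeting took up the flask below.

in all of them: D 0.10 M
- epsilon: Z 5 mM; the very flask that is asked about, followed so far
- flask: Z 5.0 mM; time 10 h

epsilon run (percent of the D charged)

| time / h | Q / % | D / % |
|---|---|---|
| 0.250 | 9.5 | 89.6 |
| 0.417 | 15.8 | 84.8 |
| 0.833 | 29.2 | 72.8 |
| 1.50 | 45.0 | 52.5 |
| 3.00 | 70.2 | 32.3 |

(scatter of a reading: 1 percentage point)

- the average divides the monomer in chains by the number of chains, living and dead together; two radicals that join make one chain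
- what may be going on: D + E -> Q + E; D + X -> E + Q; 2 E -> L; Q -> J; Z -> 2 X
- the earlier runs do not show the number of chains; that part of a forecast is a guess

1. average number of monomer units in a chain (living and dead chains, two that joined counted as one) at 10 h
2. part of the D that has reacted at 10 h

The one who made the forecast reported that Q and D sum to about the whole charge and that the first-order plot of D (pseudo-first-order) is nearly straight. The forecast is dp 60 and c 97%, with the remark “The efficiency is unknown”.

I argued for following one Z along the listed steps. It gives two X, each X has one listed way out, into E, and two E make one L. So the steps as listed make one chain per Z lost, an initiator efficiency of one, which differs from the forecast's guess.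

Then the loss of Z must be read. Averaging the columns, the mean first-order constant is 0.419 h⁻¹ at 0.250 h and 0.390 h⁻¹ at 3.00 h. If cE follows the square root of cZ, that constant falls by kd·t/4, so kd reads 0.102 h⁻¹. This is a poor reading from two points, and the forecast read 0.08 per hour.

The chain share, chains made per Z charged by 10 h, is then 63.9%. That gives 3.19 mM of chains and, on the forecast's c, dp 30.4, lower than the forecast.

    D + E → Q + E, rate k1*[E]*[D] (k = 9700 M⁻¹ s⁻¹)
    D + X → E + Q (k = 8.60 × 10⁵ M⁻¹ s⁻¹)
    2 E → L (k = 1.00 × 10⁹ M⁻¹ s⁻¹)
    Q → J (k = 7.00 × 10⁻⁷ s⁻¹)
    Z → 2 X (k = 2.70 × 10⁻⁵ s⁻¹)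

The flask gives dp 30.8 and c 97.6%, so the forecast's dp is 1.95 times the result. At 10.0 h the flask holds cL 0.00311 M, and the Z lost is 3.11 mM. The neighbouring flask is charged with 0.0020 M of Z, its other charges as in the flask, and read at the same time. The chain share gives it 1.28 mM of chains, and its 87.9% reacted then gives dp 68.8. The neighbouring flask holds cL 0.00124 M and gives dp 69.5.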